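**Retrosynthetic overview**
1. Target (20E) ⇐ photoisomerisation of its 20Z isomer ⇐ O‑acylation of (18S,20Z)‑variabilin with 15‑methylhexadecanoic acid.
2. Variabilin ⇐ C20=C21 by aldol addition/elimination of 4‑methoxy‑3‑methylfuran‑2(5H)‑one onto an (S)‑α‑methyl aldehyde, then O‑demethylation.
3. Aldehyde ⇐ C17–C18 by SN2 (inversion) of a C17 Grignard reagent on ethyl (S)‑lactate triflate (the only stereocentre, bought).
4. C17 chain ⇐ Johnson–Claisen [3,3] rearrangement of an isopropenyl carbinol (forms C15–C16, sets 12E) ⇐ geranyl acetate (7E bought), isopropenyl‑MgBr and 3‑furylmethyl‑MgCl.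
5. Ring order: no ring is built; the furan and the butenolide are bought intact (3‑(chloromethyl)furan, 3‑methyltetronic acid).

Assumption: the SMILES is taken literally, i.e. 18S and a 20E ylidene (C18 cis to the acyloxy‑bearing ring carbon, the geometric isomer of the natural 20Z series); locants follow variabilin numbering; 3‑(chloromethyl)furan and 3‑methyltetronic acid are taken as catalogue items.

**Step 1**
Reactants: 1 geranyl acetate
Product: 3 (2E)-3-methyl-6-oxohex-2-en-1-yl acetate, via secondary ozonide 2 (not isolated)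
Conditions: O3 (1.0 equiv, Sudan III end point), CH2Cl2, −78 °C; then PPh3, −78 °C → rt
Reagents that add atoms: ozone, [O-][O+]=O
Why: Chemoselective ozonolysis cleaves the electron‑rich 6,7‑alkene, while the 2,3‑alkene (deactivated by the allylic acetate) survives with its E geometry (future 7E).

**Step 2**
Reactants: 3 (2E)-3-methyl-6-oxohex-2-en-1-yl acetate; 4 isopropenylmagnesium bromide; 5 3-(chloromethyl)furan
Product: 8 (6E)-9-(furan-3-yl)-2,6-dimethylnona-1,6-dien-3-ol, via bromomagnesium alkoxide 6 (not isolated), via (furan-3-ylmethyl)magnesium chloride 7 (not isolated)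
Conditions: 4 (1.05 equiv), THF, −78 °C; then Li2CuCl4 (5 mol%) and 7 (1.5 equiv, from 5, Mg, THF, 0 °C), −30 → 0 °C; aq. NH4Cl
Reagents that add atoms: none
Why: Grignard 1,2‑addition to the aldehyde at −78 °C spares the acetate, then Cu‑catalysed SN2 (α) allylic substitution of the primary allylic acetate forms C5–C6 with retention of the E olefin; the racemic carbinol centre is erased in step 3.

**Step 3**
Reactants: 8 (6E)-9-(furan-3-yl)-2,6-dimethylnona-1,6-dien-3-ol; 9 triethyl orthoacetate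
Product: 11 ethyl (4E,8E)-11-(furan-3-yl)-4,8-dimethylundeca-4,8-dienoate, via mixed ketene acetal 10 (not isolated)
Conditions: MeC(OEt)3 (6 equiv), EtCO2H (cat.), 138 °C, EtOH distilled off
Reagents that add atoms: none
Why: Johnson–Claisen [3,3] rearrangement through a chair transition state with the chain equatorial forms the C15–C16 bond and the trisubstituted 12E olefin (>95:5).

**Step 4**
Reactants: 11 ethyl (4E,8E)-11-(furan-3-yl)-4,8-dimethylundeca-4,8-dienoate
Product: 12 (4E,8E)-11-(furan-3-yl)-4,8-dimethylundeca-4,8-dien-1-ol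
Conditions: LiAlH4, Et2O, 0 °C
Reagents that add atoms: none
Why: Hydride reduction of the ester; furan and isolated alkenes are inert.

**Step 5**
Reactants: 12 (4E,8E)-11-(furan-3-yl)-4,8-dimethylundeca-4,8-dien-1-ol
Product: 13 3-[(3E,7E)-11-bromo-4,8-dimethylundeca-3,7-dien-1-yl]furan
Conditions: CBr4, PPh3, CH2Cl2, 0 °C
Reagents that add atoms: carbon tetrabromide, BrC(Br)(Br)Br
Why: Appel bromination is neutral and therefore compatible with the acid‑sensitive furan and the trisubstituted alkenes.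

**Step 6**
Reactants: 14 ethyl (S)-lactate
Product: 15 ethyl (2S)-2-{[(trifluoromethyl)sulfonyl]oxy}propanoate
Conditions: Tf2O, 2,6-lutidine, CH2Cl2, −78 → 0 °C; used at once
Reagents that add atoms: trifluoromethanesulfonic anhydride, O=S(=O)(OS(=O)(=O)C(F)(F)F)C(F)(F)F
Why: O‑Sulfonylation does not touch the stereocentre and converts the chiral‑pool hydroxyl into an SN2 leaving group.

**Step 7**
Reactants: 13 3-[(3E,7E)-11-bromo-4,8-dimethylundeca-3,7-dien-1-yl]furan; 15 ethyl (2S)-2-{[(trifluoromethyl)sulfonyl]oxy}propanoate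
Product: 17 ethyl (2S,6E,10E)-13-(furan-3-yl)-2,6,10-trimethyltrideca-6,10-dienoate, via Grignard reagent 16 (not isolated)
Conditions: Mg, THF, 35 °C; then added to 15 (1.3 equiv), ZnCl2 (10 mol%), THF, 0 °C
Reagents that add atoms: none
Why: Zinc‑catalysed sp3–sp3 coupling of the Grignard with the α‑triflyloxy ester proceeds by clean SN2 inversion, so the (S)‑lactate centre becomes C18 (still S because the CIP ranking changes).

**Step 8**
Reactants: 17 ethyl (2S,6E,10E)-13-(furan-3-yl)-2,6,10-trimethyltrideca-6,10-dienoate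
Product: 18 (2S,6E,10E)-13-(furan-3-yl)-2,6,10-trimethyltrideca-6,10-dienal
Conditions: DIBAL-H (1.05 equiv), CH2Cl2, −78 °C; MeOH, Rochelle salt; used crude
Reagents that add atoms: none
Why: Partial ester reduction stops at the aluminium hemiacetal at −78 °C, and the neutral work‑up avoids epimerising the α‑methyl aldehyde.

**Step 9**
Reactants: 19 3-methyltetronic acid
Product: 20 4-methoxy-3-methylfuran-2(5H)-one
Conditions: Me2SO4, K2CO3, acetone, reflux
Reagents that add atoms: dimethyl sulfate, COS(=O)(=O)OC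
Why: O‑Alkylation of the vinylogous acid at O4 masks the acidic OH and makes C5 the only site for deprotonation.

**Step 10**
Reactants: 20 4-methoxy-3-methylfuran-2(5H)-one; 18 (2S,6E,10E)-13-(furan-3-yl)-2,6,10-trimethyltrideca-6,10-dienal
Product: 24 (5Z)-5-[(2S,6E,10E)-13-(furan-3-yl)-2,6,10-trimethyltrideca-6,10-dien-1-ylidene]-4-methoxy-3-methylfuran-2(5H)-one, via lithiated furanone 21 (not isolated), via lithium aldolate 22 (not isolated), via aldol mesylate 23 (not isolated)
Conditions: LDA, THF, −78 °C; 18, −78 °C; MsCl, −78 → 0 °C; DBU, 0 °C → rt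
Reagents that add atoms: none
Why: Aldol addition of the C5‑lithiated tetronate followed by mesylation and E1cB elimination gives the ylidene tetronate, mainly 20Z because the chain avoids the 4‑OMe group (expected ≥10:1); the aldol stereocentres are erased and C18 is untouched.

**Step 11**
Reactants: 24 (5Z)-5-[(2S,6E,10E)-13-(furan-3-yl)-2,6,10-trimethyltrideca-6,10-dien-1-ylidene]-4-methoxy-3-methylfuran-2(5H)-one
Product: 25 (5Z)-5-[(2S,6E,10E)-13-(furan-3-yl)-2,6,10-trimethyltrideca-6,10-dien-1-ylidene]-4-hydroxy-3-methylfuran-2(5H)-one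
Conditions: NaSEt, DMF, rt; then 1 M HCl to pH 3, 0 °C
Reagents that add atoms: none
Why: SN2 O‑demethylation by thiolate releases the tetronate anion (a carboxylate‑like leaving group), giving (18S,20Z)‑variabilin without acid stress on furan or alkenes.

**Step 12**
Reactants: 25 (5Z)-5-[(2S,6E,10E)-13-(furan-3-yl)-2,6,10-trimethyltrideca-6,10-dien-1-ylidene]-4-hydroxy-3-methylfuran-2(5H)-one; 26 15-methylhexadecanoic acid
Product: 28 (2Z)-2-[(2S,6E,10E)-13-(furan-3-yl)-2,6,10-trimethyltrideca-6,10-dien-1-ylidene]-4-methyl-5-oxo-2,5-dihydrofuran-3-yl 15-methylhexadecanoate, via 15-methylhexadecanoyl chloride 27 (not isolated)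
Conditions: 26, (COCl)2, DMF (cat.), CH2Cl2, rt, evaporate; then 25, Et3N, CH2Cl2, −20 → 0 °C, dark
Reagents that add atoms: none
Why: The triethylammonium tetronate is O‑acylated at O4 by the acid chloride (C3 is blocked by methyl, and no DMAP is used so no O→C acyl shift occurs).

**Step 13**
Reactants: 28 (2Z)-2-[(2S,6E,10E)-13-(furan-3-yl)-2,6,10-trimethyltrideca-6,10-dien-1-ylidene]-4-methyl-5-oxo-2,5-dihydrofuran-3-yl 15-methylhexadecanoate
Product: 29 (2E)-2-[(2S,6E,10E)-13-(furan-3-yl)-2,6,10-trimethyltrideca-6,10-dien-1-ylidene]-4-methyl-5-oxo-2,5-dihydrofuran-3-yl 15-methylhexadecanoate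
Conditions: hν (300 nm, Pyrex), degassed MeCN, 20 °C, to photostationary state; silica HPLC in the dark, recovered 28 re‑irradiated
Reagents that add atoms: none
Why: Photochemical Z→E isomerisation by π→π* excitation of the ylidenebutenolide gives the contra‑thermodynamic 20E isomer (about half at the photostationary state, my estimate); the isolated alkenes, the furan and C18 do not absorb and are unchanged.

**Compound list**
1 | geranyl acetate, (2E)-3,7-dimethylocta-2,6-dien-1-yl acetate | CC(=O)OC/C=C(\C)CCC=C(C)C | starting material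
2 | secondary ozonide, (2E)-5-(5,5-dimethyl-1,2,4-trioxolan-3-yl)-3-methylpent-2-en-1-yl acetate | CC(=O)OC/C=C(\C)CCC1OOC(C)(C)O1 | intermediate
3 | (2E)-3-methyl-6-oxohex-2-en-1-yl acetate | CC(=O)OC/C=C(\C)CCC=O | intermediate
4 | isopropenylmagnesium bromide (prop-1-en-2-ylmagnesium bromide) | CC(=C)[Mg]Br | starting material
5 | 3-(chloromethyl)furan | ClCc1ccoc1 | starting material
6 | bromomagnesium (6E)-8-acetoxy-2,6-dimethylocta-1,6-dien-3-olate (racemic carbinol) | CC(=O)OC/C=C(\C)CCC(O[Mg]Br)C(C)=C | intermediate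
7 | (furan-3-ylmethyl)magnesium chloride | Cl[Mg]Cc1ccoc1 | intermediate
8 | (6E)-9-(furan-3-yl)-2,6-dimethylnona-1,6-dien-3-ol (racemic carbinol, erased in step 3) | CC(=C)C(O)CC/C(C)=C/CCc1ccoc1 | intermediate
9 | triethyl orthoacetate | CC(OCC)(OCC)OCC | starting material
10 | mixed ketene acetal, 3-{(3E)-7-[(1-ethoxyethenyl)oxy]-4,8-dimethylnona-3,8-dien-1-yl}furan | C=C(OCC)OC(CC/C(C)=C/CCc1ccoc1)C(C)=C | intermediate
11 | ethyl (4E,8E)-11-(furan-3-yl)-4,8-dimethylundeca-4,8-dienoate | CCOC(=O)CC/C(C)=C/CC/C(C)=C/CCc1ccoc1 | intermediate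
12 | (4E,8E)-11-(furan-3-yl)-4,8-dimethylundeca-4,8-dien-1-ol | OCCC/C(C)=C/CC/C(C)=C/CCc1ccoc1 | intermediate
13 | 3-[(3E,7E)-11-bromo-4,8-dimethylundeca-3,7-dien-1-yl]furan | BrCCC/C(C)=C/CC/C(C)=C/CCc1ccoc1 | intermediate
14 | ethyl (S)-lactate, ethyl (2S)-2-hydroxypropanoate | C[C@H](O)C(=O)OCC | starting material
15 | ethyl (2S)-2-{[(trifluoromethyl)sulfonyl]oxy}propanoate | C[C@H](OS(=O)(=O)C(F)(F)F)C(=O)OCC | intermediate
16 | [(4E,8E)-11-(furan-3-yl)-4,8-dimethylundeca-4,8-dien-1-yl]magnesium bromide | Br[Mg]CCC/C(C)=C/CC/C(C)=C/CCc1ccoc1 | intermediate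
17 | ethyl (2S,6E,10E)-13-(furan-3-yl)-2,6,10-trimethyltrideca-6,10-dienoate | CCOC(=O)[C@@H](C)CCC/C(C)=C/CC/C(C)=C/CCc1ccoc1 | intermediate
18 | (2S,6E,10E)-13-(furan-3-yl)-2,6,10-trimethyltrideca-6,10-dienal | O=C[C@@H](C)CCC/C(C)=C/CC/C(C)=C/CCc1ccoc1 | intermediate
19 | 3-methyltetronic acid, 4-hydroxy-3-methylfuran-2(5H)-one | CC1=C(O)COC1=O | starting material
20 | 4-methoxy-3-methylfuran-2(5H)-one | COC1=C(C)C(=O)OC1 | intermediate
21 | 5-lithio-4-methoxy-3-methylfuran-2(5H)-one | COC1=C(C)C(=O)OC1[Li] | intermediate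
22 | lithium aldolate of 18 and 21 (mixture at C20 and C21, C18 S) | COC1=C(C)C(=O)OC1C(O[Li])[C@@H](C)CCC/C(C)=C/CC/C(C)=C/CCc1ccoc1 | intermediate
23 | methanesulfonate of the aldol (mixture at C20 and C21, C18 S) | COC1=C(C)C(=O)OC1C(OS(C)(=O)=O)[C@@H](C)CCC/C(C)=C/CC/C(C)=C/CCc1ccoc1 | intermediate
24 | (18S,20Z)-O-methylvariabilin, (5Z)-5-[(2S,6E,10E)-13-(furan-3-yl)-2,6,10-trimethyltrideca-6,10-dien-1-ylidene]-4-methoxy-3-methylfuran-2(5H)-one | COC1=C(C)C(=O)O/C1=C\[C@@H](C)CCC/C(C)=C/CC/C(C)=C/CCc1ccoc1 | intermediate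
25 | (18S,20Z)-variabilin, (5Z)-5-[(2S,6E,10E)-13-(furan-3-yl)-2,6,10-trimethyltrideca-6,10-dien-1-ylidene]-4-hydroxy-3-methylfuran-2(5H)-one | CC1=C(O)/C(=C/[C@@H](C)CCC/C(C)=C/CC/C(C)=C/CCc2ccoc2)OC1=O | intermediate
26 | 15-methylhexadecanoic acid | CC(C)CCCCCCCCCCCCCC(=O)O | starting material
27 | 15-methylhexadecanoyl chloride | CC(C)CCCCCCCCCCCCCC(=O)Cl | intermediate
28 | (2Z)-2-[(2S,6E,10E)-13-(furan-3-yl)-2,6,10-trimethyltrideca-6,10-dien-1-ylidene]-4-methyl-5-oxo-2,5-dihydrofuran-3-yl 15-methylhexadecanoate | CC1=C(OC(=O)CCCCCCCCCCCCCC(C)C)/C(=C/[C@@H](C)CCC/C(C)=C/CC/C(C)=C/CCc2ccoc2)OC1=O | intermediate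
29 | (2E)-2-[(2S,6E,10E)-13-(furan-3-yl)-2,6,10-trimethyltrideca-6,10-dien-1-ylidene]-4-methyl-5-oxo-2,5-dihydrofuran-3-yl 15-methylhexadecanoate | CC1=C(OC(=O)CCCCCCCCCCCCCC(C)C)/C(=C\[C@@H](C)CCC/C(C)=C/CC/C(C)=C/CCc2ccoc2)OC1=O | target

**Step count:** 13 steps in total. Longest linear sequence: 11 steps (1, 2, 3, 4, 5, 7, 8, 10, 11, 12, 13 from geranyl acetate).

**Steps most likely to fail**

Step 13. The 20E isomer is the less stable one, so each pass gives at best about half conversion, and enol‑ester photochemistry or furan photo‑oxidation may compete. The fallback sets out from aldehyde 18 and furanone 20 and comes back to the route at 29, fixing the geometry by a stereospecific elimination instead of light. Furanone 20 is silylated (TBSOTf, Et3N) to tert-butyl[(4-methoxy-3-methylfuran-2-yl)oxy]dimethylsilane F10. Its fluoride‑triggered, erythro‑selective vinylogous aldol addition to 18 (TBAF, THF, −78 °C) and chromatography give the 5,1′-erythro hydroxy lactone F11. Anti‑periplanar dehydration (PPh3, DEAD) converts the erythro relationship specifically into the E ylidene, (18S,20E)-O-methylvariabilin F12. Demethylation with LiI (2,6‑lutidine, 60 °C, dark), which avoids a thiolate that could add reversibly to the ylidene, gives (18S,20E)-variabilin F13. Acylation of F13 with 27 as in step 12 then gives 29.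

Step 7. This is an sp3–sp3 coupling at a secondary α‑triflyloxy ester with a valuable Grignard reagent; elimination, ester attack or partial racemisation would each be costly. The fallback sets out from ester 11 and comes back at aldehyde 18, buying the stereocentre instead as a Roche‑type bromide. Commercial (R)-3-bromo-2-methylpropan-1-ol is silylated to (R)-(3-bromo-2-methylpropoxy)(tert-butyl)dimethylsilane F4. F4 alkylates the lithium enolate of 11 (LDA, THF/DMPU) to give ethyl (4E,8E)-2-[(2S)-3-{[tert-butyl(dimethyl)silyl]oxy}-2-methylpropyl]-11-(furan-3-yl)-4,8-dimethylundeca-4,8-dienoate F5 (C2 epimers, irrelevant). LiOH gives the corresponding carboxylic acid F6. The now superfluous carboxyl carbon is removed by Barton reductive decarboxylation through the 2-thioxopyridin-1(2H)-yl ester F7 (t‑BuSH, hν), giving tert-butyl{[(2S,6E,10E)-13-(furan-3-yl)-2,6,10-trimethyltrideca-6,10-dien-1-yl]oxy}dimethylsilane F8. TBAF gives (2S,6E,10E)-13-(furan-3-yl)-2,6,10-trimethyltrideca-6,10-dien-1-ol F9, and Dess–Martin oxidation returns 18.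

Step 2. Two Grignard reagents are used in one flask; the furylmethyl Grignard is ambident and Wurtz‑prone, and α/γ selectivity at the allylic acetate depends on the copper catalyst. The fallback sets out from aldehyde 3 and comes back at dienol 8, replacing the Grignard by a sulfone‑stabilised furylmethyl anion. Only 4 is added to 3, and (2E)-6-hydroxy-3,7-dimethylocta-2,7-dien-1-yl acetate F1 is isolated. 3-[(Phenylsulfonyl)methyl]furan F2 is made from 5 and sodium benzenesulfinate in DMF. Its sodium salt (NaH) is allylated by F1 under Pd(PPh3)4 catalysis (Tsuji–Trost, linear E product) to give (6E)-9-(furan-3-yl)-2,6-dimethyl-9-(phenylsulfonyl)nona-1,6-dien-3-ol F3. Reductive desulfonylation (Mg, MeOH) returns 8.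

**Further compounds**
F1 | step 2 | (2E)-6-hydroxy-3,7-dimethylocta-2,7-dien-1-yl acetate | CC(=O)OC/C=C(\C)CCC(O)C(C)=C
F2 | step 2 | 3-[(phenylsulfonyl)methyl]furan | O=S(=O)(Cc1ccoc1)c1ccccc1
F3 | step 2 | (6E)-9-(furan-3-yl)-2,6-dimethyl-9-(phenylsulfonyl)nona-1,6-dien-3-ol | CC(=C)C(O)CC/C(C)=C/CC(c1ccoc1)S(=O)(=O)c1ccccc1
F4 | step 7 | (R)-(3-bromo-2-methylpropoxy)(tert-butyl)dimethylsilane | CC(C)(C)[Si](C)(C)OC[C@@H](C)CBr
F5 | step 7 | ethyl (4E,8E)-2-[(2S)-3-{[tert-butyl(dimethyl)silyl]oxy}-2-methylpropyl]-11-(furan-3-yl)-4,8-dimethylundeca-4,8-dienoate | CCOC(=O)C(C[C@H](C)CO[Si](C)(C)C(C)(C)C)CC/C(C)=C/CC/C(C)=C/CCc1ccoc1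
F6 | step 7 | (4E,8E)-2-[(2S)-3-{[tert-butyl(dimethyl)silyl]oxy}-2-methylpropyl]-11-(furan-3-yl)-4,8-dimethylundeca-4,8-dienoic acid | OC(=O)C(C[C@H](C)CO[Si](C)(C)C(C)(C)C)CC/C(C)=C/CC/C(C)=C/CCc1ccoc1
F7 | step 7 | 2-thioxopyridin-1(2H)-yl ester of F6 (Barton ester) | S=c1ccccn1OC(=O)C(C[C@H](C)CO[Si](C)(C)C(C)(C)C)CC/C(C)=C/CC/C(C)=C/CCc1ccoc1
F8 | step 7 | tert-butyl{[(2S,6E,10E)-13-(furan-3-yl)-2,6,10-trimethyltrideca-6,10-dien-1-yl]oxy}dimethylsilane | CC(C)(C)[Si](C)(C)OC[C@@H](C)CCC/C(C)=C/CC/C(C)=C/CCc1ccoc1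
F9 | step 7 | (2S,6E,10E)-13-(furan-3-yl)-2,6,10-trimethyltrideca-6,10-dien-1-ol | OC[C@@H](C)CCC/C(C)=C/CC/C(C)=C/CCc1ccoc1
F10 | step 13 | tert-butyl[(4-methoxy-3-methylfuran-2-yl)oxy]dimethylsilane | COc1coc(O[Si](C)(C)C(C)(C)C)c1C
F11 | step 13 | 5,1′-erythro-5-[(2S,6E,10E)-13-(furan-3-yl)-1-hydroxy-2,6,10-trimethyltrideca-6,10-dien-1-yl]-4-methoxy-3-methylfuran-2(5H)-one (erythro pair, C5 and C1′ not specified in the SMILES) | COC1=C(C)C(=O)OC1C(O)[C@@H](C)CCC/C(C)=C/CC/C(C)=C/CCc1ccoc1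
F12 | step 13 | (18S,20E)-O-methylvariabilin, (5E)-5-[(2S,6E,10E)-13-(furan-3-yl)-2,6,10-trimethyltrideca-6,10-dien-1-ylidene]-4-methoxy-3-methylfuran-2(5H)-one | COC1=C(C)C(=O)O/C1=C/[C@@H](C)CCC/C(C)=C/CC/C(C)=C/CCc1ccoc1
F13 | step 13 | (18S,20E)-variabilin, (5E)-5-[(2S,6E,10E)-13-(furan-3-yl)-2,6,10-trimethyltrideca-6,10-dien-1-ylidene]-4-hydroxy-3-methylfuran-2(5H)-one | CC1=C(O)/C(=C\[C@@H](C)CCC/C(C)=C/CC/C(C)=C/CCc2ccoc2)OC1=O
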